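**Retrosynthetic overview**

1. The target (25) ⇐ C2-symmetric macrocyclic bis(β-hydroxy ketone) 19, by anti-1,3-reduction (sets C1/C14), mono-O-methylation, invertive chlorination at C3/C16 and deprotection.
2. 19 ⇐ two molecules of epoxy aldehyde 16: a light-driven nickel acyl–alkyl coupling forms both C1–C2 bonds head-to-tail and closes the 22-membered ring (the only ring made; both arenes are bought).
3. 16 ⇐ aryl acetal 3 + allylic picolinate 10: anti-SN2′ arylation transfers the carbinol configuration to C7/C20; hydrogenation turns the new butenyl group into butyl.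
4. 10 ⇐ cross-metathesis of (S)-pent-1-en-3-ol 8 (from (S)-1,2-epoxybutane) with (R)-1-chlorohept-6-en-2-ol 6 (from (R)-epichlorohydrin); 3 ⇐ 3,5-dihydroxybenzaldehyde.

Assumption: the SMILES is taken as drawn (butyl-bearing carbons R, chlorinated carbons S, benzylic carbinol carbons S); bridges are numbered C1–C7 and C14–C20, arene carbons C8–C13 (C8 on C7, C11 on C14) and C21–C26 (C21 on C20, C24 on C1), with OMe on C1 and OH on C14.

**Route**

Step 1
Reactants: 1 3,5-dihydroxybenzaldehyde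
Product: 2 3,5-bis(methoxymethoxy)benzaldehyde
Conditions: MOMCl (2.6 equiv), iPr2NEt, CH2Cl2, 0 → 23 °C
Reagents that add atoms: chloromethyl methyl ether COCCl
Why: Williamson-type O-alkylation of both phenols gives acetal ethers that later direct ortho-lithiation, tolerate all subsequent steps and leave under mild acid.

Step 2
Reactants: 2 3,5-bis(methoxymethoxy)benzaldehyde
Product: 3 1-(dimethoxymethyl)-3,5-bis(methoxymethoxy)benzene
Conditions: HC(OMe)3, PPTS (5 mol %), MeOH, 23 °C; Et3N quench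
Reagents that add atoms: trimethyl orthoformate COC(OC)OC
Why: Acid-catalysed acetalization with orthoformate as water scavenger masks the aldehyde against the aryllithium chemistry, and aryl MOM ethers survive PPTS in dry methanol.

Step 3
Reactants: 4 (R)-epichlorohydrin; 5 but-3-en-1-ylmagnesium bromide
Product: 6 (2R)-1-chlorohept-6-en-2-ol
Conditions: CuI (10 mol %), THF, −40 → −20 °C; aq NH4Cl
Reagents that add atoms: none
Why: Copper-catalysed Grignard opening of the epoxide at its CH2 terminus (SN2) does not touch the C–O stereocenter, so the bought (R) center becomes the future C3/C16 carbinol.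

Step 4
Reactants: 7 (S)-1,2-epoxybutane
Product: 8 (3S)-pent-1-en-3-ol
Conditions: Me3S+ I− (3 equiv), n-BuLi (3 equiv), THF, −10 → 23 °C
Reagents that add atoms: trimethylsulfonium iodide C[S+](C)C.[I-]
Why: Dimethylsulfonium methylide opens the epoxide at CH2 and the betaine eliminates Me2S (one-carbon homologation of an epoxide to an allylic alcohol), leaving the bought stereocenter untouched.

Step 5
Reactants: 6 (2R)-1-chlorohept-6-en-2-ol; 8 (3S)-pent-1-en-3-ol
Product: 9 (3S,4E,9R)-10-chlorodec-4-ene-3,9-diol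
Conditions: second-generation Hoveyda–Grubbs catalyst RuCl2(H2IMes)(=CH-C6H4-2-OiPr) (3 mol %), 8 (3 equiv), CH2Cl2, 40 °C
Reagents that add atoms: none
Why: Olefin cross-metathesis of a secondary allylic alcohol with a terminal alkene is reliably E-selective when the cheap partner is used in excess, and neither stereocenter is involved.

Step 6
Reactants: 9 (3S,4E,9R)-10-chlorodec-4-ene-3,9-diol
Product: 10 (3S,4E,9R)-10-chlorodec-4-ene-3,9-diyl di(pyridine-2-carboxylate)
Conditions: picolinic acid (3 equiv), DCC (3 equiv), DMAP (0.3 equiv), CH2Cl2, 0 → 23 °C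
Reagents that add atoms: pyridine-2-carboxylic acid OC(=O)c1ccccn1
Why: Steglich esterification acylates both alcohols, making the allylic picolinate a chelating leaving group for step 7 and the other picolinate a protecting group for the chlorohydrin.

Step 7
Reactants: 3 1-(dimethoxymethyl)-3,5-bis(methoxymethoxy)benzene; 10 (3S,4E,9R)-10-chlorodec-4-ene-3,9-diyl di(pyridine-2-carboxylate)
Product: 13 (2R,6S,7E)-1-chloro-6-[4-(dimethoxymethyl)-2,6-bis(methoxymethoxy)phenyl]dec-7-en-2-yl pyridine-2-carboxylate, via aryllithium 11 (not isolated), via arylmagnesium bromide 12 (not isolated)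
Conditions: 3 (2.5 equiv), n-BuLi, THF, 0 °C; MgBr2·OEt2, 0 °C; CuBr·SMe2 (0.5 equiv), −78 °C; then 10, −78 → −30 °C
Reagents that add atoms: none
Why: Directed ortho-lithiation between the two OMOM groups, transmetalation, then a copper-mediated anti-SN2′ allylic substitution of the magnesium-chelated allylic picolinate (H-in-plane conformer, aryl delivered anti to the leaving group) transfers the (S)-carbinol configuration to the new benzylic center and gives the E-butenyl group, while the non-allylic picolinate and the primary chloride are inert.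

Step 8
Reactants: 13 (2R,6S,7E)-1-chloro-6-[4-(dimethoxymethyl)-2,6-bis(methoxymethoxy)phenyl]dec-7-en-2-yl pyridine-2-carboxylate
Product: 14 (2R,6R)-1-chloro-6-[4-(dimethoxymethyl)-2,6-bis(methoxymethoxy)phenyl]decan-2-yl pyridine-2-carboxylate
Conditions: H2 (1 atm), 5% Pt/C, EtOAc, 23 °C
Reagents that add atoms: none
Why: Heterogeneous hydrogenation of the disubstituted alkene completes the butyl group without touching C–Cl, acetal, MOM or pyridine, and the benzylic descriptor changes from S to R only because the substituent ranking changes.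

Step 9
Reactants: 14 (2R,6R)-1-chloro-6-[4-(dimethoxymethyl)-2,6-bis(methoxymethoxy)phenyl]decan-2-yl pyridine-2-carboxylate
Product: 16 3,5-bis(methoxymethoxy)-4-{(4R)-1-[(2R)-oxiran-2-yl]octan-4-yl}benzaldehyde, via chlorohydrin aldehyde 15 (not isolated)
Conditions: AcOH–THF–H2O (3:1:1), 40 °C; concentrate; K2CO3, MeOH, 23 °C
Reagents that add atoms: water O
Why: Mild aqueous acid hydrolyses the dimethyl acetal but not the aryl MOM ethers, then methanolysis of the activated picolinate frees the alkoxide, which closes the epoxide by intramolecular Williamson displacement of the primary chloride with retention at the carbinol carbon.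

Step 10
Reactants: 16 3,5-bis(methoxymethoxy)-4-{(4R)-1-[(2R)-oxiran-2-yl]octan-4-yl}benzaldehyde (two molecules)
Product: 19 (3R,7R,16R,20R)-7,20-dibutyl-3,16-dihydroxy-9,13,22,26-tetrakis(methoxymethoxy)[7.7]paracyclophane-1,14-dione, via bromohydrin 17 (not isolated), via linear dimer 18 (not isolated)
Conditions: [Ir(dF(CF3)ppy)2(dtbbpy)]PF6 (2 mol %), NiBr2(dtbbpy) (10 mol %), quinuclidine (30 mol %), quinuclidinium bromide (40 mol %), 1,4-dioxane–MeCN (4:1), 5 mM, 450 nm LEDs, 30 °C
Reagents that add atoms: none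
Why: Proposed new method: a bromide-relay acylation of an epoxide by an aldehyde C–H bond, run as a head-to-tail cyclodimerization. Quinuclidinium bromide reversibly opens the terminal epoxide at CH2 to bromohydrin 17, leaving the carbinol stereocenter untouched. The excited trivalent iridium photocatalyst oxidises quinuclidine to its radical cation, which abstracts the hydridic formyl hydrogen to give an aroyl radical that does not decarbonylate. Low-valent nickel captures this radical, adds the primary C–Br bond and reductively eliminates from trivalent nickel to forge C1–C2, returning HBr to the relay, so the net change is ArCHO + epoxide → β-hydroxy ketone with no stoichiometric reagent. The first coupling is intermolecular (18) and the second closes the 22-membered ring, because a single monomer cannot bridge its own para positions. The closest known reactions are the nickel/photoredox/hydrogen-atom-transfer acylation of alkyl bromides by aldehydes, nickel cross-electrophile couplings of epoxides through in situ halohydrins, and kinetic head-to-tail olefination cyclodimerizations to [7.7]paracyclophanes.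

Step 11
Reactants: 19 (3R,7R,16R,20R)-7,20-dibutyl-3,16-dihydroxy-9,13,22,26-tetrakis(methoxymethoxy)[7.7]paracyclophane-1,14-dione
Product: 20 (1S,3R,7R,14S,16R,20R)-7,20-dibutyl-1,14-dihydroxy-9,13,22,26-tetrakis(methoxymethoxy)[7.7]paracyclophane-3,16-diyl dibenzoate
Conditions: SmI2 (0.6 equiv), PhCHO (12 equiv), THF, −10 °C
Reagents that add atoms: benzaldehyde O=Cc1ccccc1
Why: Evans–Tishchenko reduction, in which the samarium-bound hemiacetal of each C3/C16 hydroxyl with benzaldehyde delivers hydride to the ketone through a six-membered chair transition state, gives the anti-1,3-diol (C1/C14 = S) and at the same time leaves the benzoate on the C3/C16 oxygen and the new benzylic carbinol free.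

Step 12
Reactants: 20 (1S,3R,7R,14S,16R,20R)-7,20-dibutyl-1,14-dihydroxy-9,13,22,26-tetrakis(methoxymethoxy)[7.7]paracyclophane-3,16-diyl dibenzoate
Product: 22 (1S,3R,7R,14S,16R,20R)-7,20-dibutyl-1-methoxy-9,13,22,26-tetrakis(methoxymethoxy)-14-(triethylsilyloxy)[7.7]paracyclophane-3,16-diyl dibenzoate, via monomethyl ether 21 (not isolated)
Conditions: MeOTf (1.1 equiv), 2,6-di-tert-butyl-4-methylpyridine, CH2Cl2, 0 → 23 °C; then imidazole, Et3SiCl, 23 °C
Reagents that add atoms: methyl trifluoromethanesulfonate COS(=O)(=O)C(F)(F)F; chlorotriethylsilane CC[Si](Cl)(CC)CC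
Why: Non-basic O-methylation (no benzoate migration) of the two homotopic carbinols of the C2-symmetric diol is stopped at the statistical maximum of the single possible mono-ether (about half), and the remaining carbinol is silylated in the same flask, with the separable bis-silyl by-product desilylated and recycled and no stereocenter touched.

Step 13
Reactants: 22 (1S,3R,7R,14S,16R,20R)-7,20-dibutyl-1-methoxy-9,13,22,26-tetrakis(methoxymethoxy)-14-(triethylsilyloxy)[7.7]paracyclophane-3,16-diyl dibenzoate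
Product: 23 (1S,3R,7R,14S,16R,20R)-7,20-dibutyl-1-methoxy-9,13,22,26-tetrakis(methoxymethoxy)-14-(triethylsilyloxy)[7.7]paracyclophane-3,16-diol
Conditions: iBu2AlH (8 equiv), CH2Cl2, −78 °C; aq Rochelle salt
Reagents that add atoms: none
Why: Reductive ester cleavage at low temperature frees both C3/C16 alcohols without affecting the silyl, MOM or methyl ethers.

Step 14
Reactants: 23 (1S,3R,7R,14S,16R,20R)-7,20-dibutyl-1-methoxy-9,13,22,26-tetrakis(methoxymethoxy)-14-(triethylsilyloxy)[7.7]paracyclophane-3,16-diol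
Product: 24 (1S,3S,7R,14S,16S,20R)-7,20-dibutyl-3,16-dichloro-1-methoxy-9,13,22,26-tetrakis(methoxymethoxy)-14-(triethylsilyloxy)[7.7]paracyclophane
Conditions: PPh3 (6 equiv), CCl4, pyridine, MeCN, 60 °C
Reagents that add atoms: tetrachloromethane ClC(Cl)(Cl)Cl
Why: Appel reaction, in which chloride displaces each alkoxyphosphonium group by SN2 with inversion, turns the two (R)-carbinols derived from epichlorohydrin into the (S)-chlorides.

Step 15
Reactants: 24 (1S,3S,7R,14S,16S,20R)-7,20-dibutyl-3,16-dichloro-1-methoxy-9,13,22,26-tetrakis(methoxymethoxy)-14-(triethylsilyloxy)[7.7]paracyclophane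
Product: 25 (1S,3S,7R,14S,16S,20R)-7,20-dibutyl-3,16-dichloro-1-methoxy[7.7]paracyclophane-9,13,14,22,26-pentol
Conditions: 3 M aq HCl–THF (1:3), 40 °C
Reagents that add atoms: none
Why: Acid hydrolysis removes the four aryl MOM acetals and the silyl ether in one operation, while the benzylic C–O bonds (on rings whose oxygens are meta and therefore not cation-stabilising) and the secondary chlorides are not ionised in this non-alcoholic medium.

**Compound list**

1 | 3,5-dihydroxybenzaldehyde | O=Cc1cc(O)cc(O)c1 | starting material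
2 | 3,5-bis(methoxymethoxy)benzaldehyde | O=Cc1cc(OCOC)cc(OCOC)c1 | intermediate
3 | 1-(dimethoxymethyl)-3,5-bis(methoxymethoxy)benzene | COC(OC)c1cc(OCOC)cc(OCOC)c1 | intermediate
4 | (R)-epichlorohydrin, (2R)-2-(chloromethyl)oxirane | ClC[C@H]1CO1 | starting material
5 | but-3-en-1-ylmagnesium bromide | C=CCC[Mg]Br | starting material
6 | (2R)-1-chlorohept-6-en-2-ol | ClC[C@H](O)CCCC=C | intermediate
7 | (S)-1,2-epoxybutane, (2S)-2-ethyloxirane | CC[C@H]1CO1 | starting material
8 | (3S)-pent-1-en-3-ol | CC[C@H](O)C=C | intermediate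
9 | (3S,4E,9R)-10-chlorodec-4-ene-3,9-diol | CC[C@H](O)/C=C/CCC[C@@H](O)CCl | intermediate
10 | (3S,4E,9R)-10-chlorodec-4-ene-3,9-diyl di(pyridine-2-carboxylate) | CC[C@H](OC(=O)c1ccccn1)/C=C/CCC[C@@H](OC(=O)c1ccccn1)CCl | intermediate
11 | [4-(dimethoxymethyl)-2,6-bis(methoxymethoxy)phenyl]lithium | [Li]c1c(OCOC)cc(C(OC)OC)cc1OCOC | intermediate
12 | [4-(dimethoxymethyl)-2,6-bis(methoxymethoxy)phenyl]magnesium bromide | Br[Mg]c1c(OCOC)cc(C(OC)OC)cc1OCOC | intermediate
13 | (2R,6S,7E)-1-chloro-6-[4-(dimethoxymethyl)-2,6-bis(methoxymethoxy)phenyl]dec-7-en-2-yl pyridine-2-carboxylate | ClC[C@H](OC(=O)c1ccccn1)CCC[C@@H](/C=C/CC)c1c(OCOC)cc(C(OC)OC)cc1OCOC | intermediate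
14 | (2R,6R)-1-chloro-6-[4-(dimethoxymethyl)-2,6-bis(methoxymethoxy)phenyl]decan-2-yl pyridine-2-carboxylate | ClC[C@H](OC(=O)c1ccccn1)CCC[C@@H](CCCC)c1c(OCOC)cc(C(OC)OC)cc1OCOC | intermediate
15 | (2R,6R)-1-chloro-6-[4-formyl-2,6-bis(methoxymethoxy)phenyl]decan-2-yl pyridine-2-carboxylate | O=Cc1cc(OCOC)c([C@H](CCCC)CCC[C@@H](OC(=O)c2ccccn2)CCl)c(OCOC)c1 | intermediate
16 | 3,5-bis(methoxymethoxy)-4-{(4R)-1-[(2R)-oxiran-2-yl]octan-4-yl}benzaldehyde | O=Cc1cc(OCOC)c([C@H](CCCC)CCC[C@@H]2CO2)c(OCOC)c1 | intermediate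
17 | 4-[(5R,9R)-10-bromo-9-hydroxydecan-5-yl]-3,5-bis(methoxymethoxy)benzaldehyde | O=Cc1cc(OCOC)c([C@H](CCCC)CCC[C@@H](O)CBr)c(OCOC)c1 | intermediate
18 | linear head-to-tail dimer: aryl ketone joining the formyl carbon of one unit to the CH2 of the other, free CHO at one end and (R)-bromohydrin at the other | O=Cc1cc(OCOC)c([C@H](CCCC)CCC[C@@H](O)CC(=O)c2cc(OCOC)c([C@H](CCCC)CCC[C@@H](O)CBr)c(OCOC)c2)c(OCOC)c1 | intermediate
19 | (3R,7R,16R,20R)-7,20-dibutyl-3,16-dihydroxy-9,13,22,26-tetrakis(methoxymethoxy)[7.7]paracyclophane-1,14-dione | CCCC[C@@H]1CCC[C@@H](O)CC(=O)c2cc(OCOC)c(c(OCOC)c2)[C@H](CCCC)CCC[C@@H](O)CC(=O)c2cc(OCOC)c1c(OCOC)c2 | intermediate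
20 | (1S,3R,7R,14S,16R,20R)-7,20-dibutyl-1,14-dihydroxy-9,13,22,26-tetrakis(methoxymethoxy)[7.7]paracyclophane-3,16-diyl dibenzoate | CCCC[C@@H]1CCC[C@@H](OC(=O)c3ccccc3)C[C@H](O)c2cc(OCOC)c(c(OCOC)c2)[C@H](CCCC)CCC[C@@H](OC(=O)c3ccccc3)C[C@H](O)c2cc(OCOC)c1c(OCOC)c2 | intermediate
21 | (1S,3R,7R,14S,16R,20R)-7,20-dibutyl-14-hydroxy-1-methoxy-9,13,22,26-tetrakis(methoxymethoxy)[7.7]paracyclophane-3,16-diyl dibenzoate | CCCC[C@@H]1CCC[C@@H](OC(=O)c3ccccc3)C[C@H](OC)c2cc(OCOC)c(c(OCOC)c2)[C@H](CCCC)CCC[C@@H](OC(=O)c3ccccc3)C[C@H](O)c2cc(OCOC)c1c(OCOC)c2 | intermediate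
22 | (1S,3R,7R,14S,16R,20R)-7,20-dibutyl-1-methoxy-9,13,22,26-tetrakis(methoxymethoxy)-14-(triethylsilyloxy)[7.7]paracyclophane-3,16-diyl dibenzoate | CCCC[C@@H]1CCC[C@@H](OC(=O)c3ccccc3)C[C@H](OC)c2cc(OCOC)c(c(OCOC)c2)[C@H](CCCC)CCC[C@@H](OC(=O)c3ccccc3)C[C@H](O[Si](CC)(CC)CC)c2cc(OCOC)c1c(OCOC)c2 | intermediate
23 | (1S,3R,7R,14S,16R,20R)-7,20-dibutyl-1-methoxy-9,13,22,26-tetrakis(methoxymethoxy)-14-(triethylsilyloxy)[7.7]paracyclophane-3,16-diol | CCCC[C@@H]1CCC[C@@H](O)C[C@H](OC)c2cc(OCOC)c(c(OCOC)c2)[C@H](CCCC)CCC[C@@H](O)C[C@H](O[Si](CC)(CC)CC)c2cc(OCOC)c1c(OCOC)c2 | intermediate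
24 | (1S,3S,7R,14S,16S,20R)-7,20-dibutyl-3,16-dichloro-1-methoxy-9,13,22,26-tetrakis(methoxymethoxy)-14-(triethylsilyloxy)[7.7]paracyclophane | CCCC[C@@H]1CCC[C@H](Cl)C[C@H](OC)c2cc(OCOC)c(c(OCOC)c2)[C@H](CCCC)CCC[C@H](Cl)C[C@H](O[Si](CC)(CC)CC)c2cc(OCOC)c1c(OCOC)c2 | intermediate
25 | (1S,3S,7R,14S,16S,20R)-7,20-dibutyl-3,16-dichloro-1-methoxy[7.7]paracyclophane-9,13,14,22,26-pentol | CCCC[C@@H]1CCC[C@H](Cl)C[C@H](OC)c2cc(O)c(c(O)c2)[C@H](CCCC)CCC[C@H](Cl)C[C@H](O)c2cc(O)c1c(O)c2 | target

**Step count and risks**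

Total: 15 steps. Longest linear sequence: 12 steps (7 → 8 → 9 → 10 → 13 → 14 → 16 → 19 → 20 → 22 → 23 → 24 → 25).

Step 10 (the proposed new reaction; most likely to fail). Risks are oligomers instead of the cyclic dimer, hydrogen abstraction from the MOM OCH2O or carbinol C–H bonds, and β-oxygen elimination at nickel. The fallback uses known polar acyl-anion chemistry; it sets out from 15 (isolated by stopping step 9 after the acid stage) and comes back at 19. 1,3-Propanedithiol with catalytic I2 in CH2Cl2 converts the aldehyde into (2R,6R)-1-chloro-6-[4-(1,3-dithian-2-yl)-2,6-bis(methoxymethoxy)phenyl]decan-2-yl pyridine-2-carboxylate F9. K2CO3 in MeOH gives 2-{3,5-bis(methoxymethoxy)-4-[(4R)-1-[(2R)-oxiran-2-yl]octan-4-yl]phenyl}-1,3-dithiane F10. n-BuLi (THF, −78 → 0 °C, 2 mM) lithiates the dithiane, which opens the epoxide of a second molecule and then closes the ring to the macrocyclic bis(1,3-dithiane) diol F11 (Corey–Seebach alkylation of epoxides). MeI and CaCO3 in aqueous MeCN unmask both ketones to give 19.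

Step 7 (transfer of a doubly ortho-substituted aryl group from copper). The fallback reverses the roles so that an unhindered alkylcopper attacks a benzylic allylic terminus; it sets out from 3 and 4 and comes back at 16. Aryllithium 11 from 3 is quenched with I2 to give 5-(dimethoxymethyl)-2-iodo-1,3-bis(methoxymethoxy)benzene F1. Sonogashira coupling with commercial (S)-but-3-yn-2-ol (PdCl2(PPh3)2, CuI, Et3N) gives (2S)-4-[4-(dimethoxymethyl)-2,6-bis(methoxymethoxy)phenyl]but-3-yn-2-ol F2. NaAlH2(OCH2CH2OMe)2 reduces it to (2S,3E)-4-[4-(dimethoxymethyl)-2,6-bis(methoxymethoxy)phenyl]but-3-en-2-ol F3, and picolinic acid with DCC gives its pyridine-2-carboxylate F4. n-BuMgBr with catalytic CuBr·SMe2 adds anti-SN2′ at the aryl-bearing terminus to give 5-(dimethoxymethyl)-1,3-bis(methoxymethoxy)-2-[(2E,4R)-oct-2-en-4-yl]benzene F5. Cross-metathesis with (2R)-1-chloropent-4-en-2-ol F6 (from 4 and vinylmagnesium bromide, CuI) gives (2R,4E,6R)-1-chloro-6-[4-(dimethoxymethyl)-2,6-bis(methoxymethoxy)phenyl]dec-4-en-2-ol F7. H2 over Pt/C gives (2R,6R)-1-chloro-6-[4-(dimethoxymethyl)-2,6-bis(methoxymethoxy)phenyl]decan-2-ol F8, which the two-stage unmasking of step 9 converts to 16.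

Step 14 (two invertive chlorinations on the macrocycle; elimination or incomplete inversion). The fallback separates activation from displacement; it sets out from 23 and comes back at 24. MsCl and Et3N in CH2Cl2 at 0 °C give the (1S,3R,7R,14S,16R,20R)-3,16-bis(methanesulfonate) F12, which LiCl in DMF at 60 °C displaces by clean SN2 inversion to give 24.

**Further compounds**

F1 | step 7 | 5-(dimethoxymethyl)-2-iodo-1,3-bis(methoxymethoxy)benzene | COC(OC)c1cc(OCOC)c(I)c(OCOC)c1
F2 | step 7 | (2S)-4-[4-(dimethoxymethyl)-2,6-bis(methoxymethoxy)phenyl]but-3-yn-2-ol | C[C@H](O)C#Cc1c(OCOC)cc(C(OC)OC)cc1OCOC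
F3 | step 7 | (2S,3E)-4-[4-(dimethoxymethyl)-2,6-bis(methoxymethoxy)phenyl]but-3-en-2-ol | C[C@H](O)/C=C/c1c(OCOC)cc(C(OC)OC)cc1OCOC
F4 | step 7 | (2S,3E)-4-[4-(dimethoxymethyl)-2,6-bis(methoxymethoxy)phenyl]but-3-en-2-yl pyridine-2-carboxylate | C[C@H](OC(=O)c1ccccn1)/C=C/c1c(OCOC)cc(C(OC)OC)cc1OCOC
F5 | step 7 | 5-(dimethoxymethyl)-1,3-bis(methoxymethoxy)-2-[(2E,4R)-oct-2-en-4-yl]benzene | C/C=C/[C@@H](CCCC)c1c(OCOC)cc(C(OC)OC)cc1OCOC
F6 | step 7 | (2R)-1-chloropent-4-en-2-ol | ClC[C@H](O)CC=C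
F7 | step 7 | (2R,4E,6R)-1-chloro-6-[4-(dimethoxymethyl)-2,6-bis(methoxymethoxy)phenyl]dec-4-en-2-ol | ClC[C@H](O)C/C=C/[C@@H](CCCC)c1c(OCOC)cc(C(OC)OC)cc1OCOC
F8 | step 7 | (2R,6R)-1-chloro-6-[4-(dimethoxymethyl)-2,6-bis(methoxymethoxy)phenyl]decan-2-ol | ClC[C@H](O)CCC[C@@H](CCCC)c1c(OCOC)cc(C(OC)OC)cc1OCOC
F9 | step 10 | (2R,6R)-1-chloro-6-[4-(1,3-dithian-2-yl)-2,6-bis(methoxymethoxy)phenyl]decan-2-yl pyridine-2-carboxylate | ClC[C@H](OC(=O)c1ccccn1)CCC[C@@H](CCCC)c1c(OCOC)cc(C2SCCCS2)cc1OCOC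
F10 | step 10 | 2-{3,5-bis(methoxymethoxy)-4-[(4R)-1-[(2R)-oxiran-2-yl]octan-4-yl]phenyl}-1,3-dithiane | CCCC[C@H](CCC[C@@H]1CO1)c1c(OCOC)cc(C2SCCCS2)cc1OCOC
F11 | step 10 | (3R,7R,16R,20R)-7,20-dibutyl-9,13,22,26-tetrakis(methoxymethoxy)[7.7]paracyclophane-3,16-diol with C1 and C14 each as a spiro 1,3-dithiane | CCCC[C@@H]1CCC[C@@H](O)CC3(SCCCS3)c2cc(OCOC)c(c(OCOC)c2)[C@H](CCCC)CCC[C@@H](O)CC3(SCCCS3)c2cc(OCOC)c1c(OCOC)c2
F12 | step 14 | (1S,3R,7R,14S,16R,20R)-7,20-dibutyl-1-methoxy-9,13,22,26-tetrakis(methoxymethoxy)-14-(triethylsilyloxy)[7.7]paracyclophane-3,16-diyl dimethanesulfonate | CCCC[C@@H]1CCC[C@@H](OS(C)(=O)=O)C[C@H](OC)c2cc(OCOC)c(c(OCOC)c2)[C@H](CCCC)CCC[C@@H](OS(C)(=O)=O)C[C@H](O[Si](CC)(CC)CC)c2cc(OCOC)c1c(OCOC)c2
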